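**Plan**
- **Cuts, in retrosynthetic order:** the three O–benzyl bonds; the lactone Cα–CH2Ar bond (enolate alkylation); the lactone C–O bond and the aryl–CH= bond at C5 of the dihydrobenzofuran (Heck reaction with an itaconate half-ester); last, the C3–C3a bond of the dihydrobenzofuran.
- **Enabling feature:** in the ring O1–C2–C3–C3a–C7a, C3 carries both the benzo carbon C3a and an exocyclic one-carbon unit (CH2OH). Putting that carbon back between C3 and C3a gives the six-membered ring O1–C2–C3–C4(=O)–C4a–C8a of a flavanone. The five-membered ring is therefore the product of an oxidative 1,2-aryl shift (6→5) that expels C4 as an ester, makes C3–C3a and sets C3 in one event.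
- **Forward order of rings:** pyranone of chromone 4, then (S)-flavanone 7, then contraction to dihydrobenzofuran 10, then the C5 side chain, then butyrolactone 17, then the second benzyl group.
- **Stereochemistry:** C2 comes from a ligand-controlled conjugate addition. C3 comes from the stereospecific shift (inversion at C–I, 2,3-trans). Lactone Cβ comes from Rh-catalysed asymmetric hydrogenation. Cα comes from alkylation anti to the Cβ substituent.
- **Helper:** a pivalate on the C2-aryl group lowers its migratory aptitude and suppresses C2–O ionisation. It is lost without an extra step in the ester reduction.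

Key step: step 5

Assumption: the sense of induction of the chiral catalysts in steps 4 and 9 is assigned by analogy with cyclic enones and itaconates, and the antipodal ligand is used if either proves opposite; 1, 5, 13 and 18 are taken as catalogue compounds.

Step 1
Reactants: 1 1-(2-hydroxy-3-methoxyphenyl)ethan-1-one
Product: 2 1-(5-bromo-2-hydroxy-3-methoxyphenyl)ethan-1-one
Conditions: NBS (1.05 equiv), MeCN, 0 °C to rt
Reagents that add atoms: N-bromosuccinimide, O=C1CCC(=O)N1Br
Why: Electrophilic aromatic bromination should go para to the free OH (C5), the only open position activated by it and also meta to the acetyl group; no stereocentre is formed.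

Step 2
Reactants: 2 1-(5-bromo-2-hydroxy-3-methoxyphenyl)ethan-1-one
Product: 4 6-bromo-8-methoxy-4H-chromen-4-one, via enaminone 3 (not isolated)
Conditions: DMF dimethyl acetal, toluene, 100 °C; concentrate; conc. HCl, CH2Cl2, 40 °C
Reagents that add atoms: N,N-dimethylformamide dimethyl acetal, COC(OC)N(C)C
Why: Condensation of the methyl ketone with the amide acetal followed by acid-induced addition–elimination of the phenol OH on the vinylogous amide is the standard enaminone route to 2,3-unsubstituted chromones.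

Step 3
Reactants: 5 (4-hydroxy-3-methoxyphenyl)boronic acid
Product: 6 [3-methoxy-4-(pivaloyloxy)phenyl]boronic acid
Conditions: PivCl (1.1 equiv), pyridine, THF, 0 °C to rt; aqueous work-up
Reagents that add atoms: pivaloyl chloride, CC(C)(C)C(=O)Cl
Why: O-acylation of the phenol installs the acid-stable, electron-withdrawing helper needed in step 5, and any mixed B–O acyl species should be hydrolysed back to B(OH)2 on work-up.

Step 4
Reactants: 4 6-bromo-8-methoxy-4H-chromen-4-one; 6 [3-methoxy-4-(pivaloyloxy)phenyl]boronic acid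
Product: 7 (2S)-6-bromo-8-methoxy-2-[3-methoxy-4-(pivaloyloxy)phenyl]chroman-4-one
Conditions: Pd(OCOCF3)2 (5 mol %), (R)-t-BuPyOx (6 mol %), NH4PF6 (30 mol %), H2O (5 equiv), ClCH2CH2Cl, 60 °C
Reagents that add atoms: none
Why: Pd(II)-catalysed asymmetric conjugate addition of an arylboronic acid to a chromone, in which the tert-butyl oxazoline quadrant fixes the face of C2 in the migratory insertion of aryl–Pd across C2=C3, and the metal stays Pd(II) so that the C–Br bond and the pivalate are untouched.

Step 5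
Reactants: 7 (2S)-6-bromo-8-methoxy-2-[3-methoxy-4-(pivaloyloxy)phenyl]chroman-4-one
Product: 10 methyl (2S,3S)-5-bromo-7-methoxy-2-[3-methoxy-4-(pivaloyloxy)phenyl]-2,3-dihydrobenzofuran-3-carboxylate, via enol ether 8 (not isolated), via iodane ketal 9 (not isolated)
Conditions: PhI(OAc)2 (1.2 equiv), conc. H2SO4 (0.5–1 equiv), HC(OMe)3 (solvent), rt; aqueous NaHCO3 work-up
Reagents that add atoms: trimethyl orthoformate, COC(OC)OC; (diacetoxyiodo)benzene, CC(=O)OI(OC(C)=O)c1ccccc1 (its atoms stay only in 9)
Why: Acid and orthoformate turn ketone 7 into enol ether 8, the iodine(III) electrophile attacks C3 on the face opposite the equatorial C2 aryl group and methanol caps C4, giving the 2,3-trans diequatorial iodane ketal 9 whose C4–C4a bond is antiperiplanar to C3–I. Departure of iodobenzene is accompanied by a 1,2-shift of the benzo carbon C4a from C4 to C3, assisted by the ortho ring oxygen, and the dimethoxycarbenium ion left at the now exocyclic C4 collapses to the methyl ester. The closest known reaction type is the iodine(III)- or thallium(III)-mediated oxidative ring contraction of flavanones in trimethyl orthoformate to trans-2-aryl-2,3-dihydrobenzofuran-3-carboxylates, the cyclic counterpart of the aryl methyl ketone to arylacetate rearrangement. The ring O1–C2–C3–C3a–C7a is closed by C3–C4a bond formation within the shift (3-exo-tet attack of the ipso carbon on C3 through a bridged phenonium ion, then cleavage of C4–C4a) and not by cyclisation of an open chain. C2 is not touched and keeps its S configuration, while the new centre C3 is set by inversion at the carbon that bore iodine, which translates the trans relation of 9 into the 2,3-trans (2S,3S) ester. The selectivity needed is migration of the A ring instead of the C2 aryl group (isoflavone pathway) without ionisation of C2–O; the C4 ketal penalises the diaxial conformer required for the C2-aryl shift, and the pivalate para to C2 makes that ring a poor migrating and cation-stabilising group.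

Step 6
Reactants: 10 methyl (2S,3S)-5-bromo-7-methoxy-2-[3-methoxy-4-(pivaloyloxy)phenyl]-2,3-dihydrobenzofuran-3-carboxylate
Product: 11 4-[(2S,3R)-5-bromo-3-(hydroxymethyl)-7-methoxy-2,3-dihydrobenzofuran-2-yl]-2-methoxyphenol
Conditions: LiAlH4 (3 equiv), THF, 0 °C; Rochelle salt work-up
Reagents that add atoms: none
Why: Hydride reduction converts the methyl ester into the hydroxymethyl group and removes the pivalate helper in the same operation, hydride addition being faster than enolisation so that C3 is kept (the descriptor changes to R only through the priority change) and the aryl bromide survives at 0 °C.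

Step 7
Reactants: 11 4-[(2S,3R)-5-bromo-3-(hydroxymethyl)-7-methoxy-2,3-dihydrobenzofuran-2-yl]-2-methoxyphenol
Product: 12 (2S,3R)-2-[4-(benzyloxy)-3-methoxyphenyl]-3-[(benzyloxy)methyl]-5-bromo-7-methoxy-2,3-dihydrobenzofuran
Conditions: NaH (2.5 equiv), BnBr (2.4 equiv), n-Bu4NI (cat.), DMF, 0 °C to rt
Reagents that add atoms: benzyl bromide, BrCc1ccccc1
Why: A double Williamson etherification protects phenol and primary alcohol at once, and even a reversible quinone-methide opening of the phenoxide would re-close 2,3-trans under control of the intact C3 centre.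

Step 8
Reactants: 12 (2S,3R)-2-[4-(benzyloxy)-3-methoxyphenyl]-3-[(benzyloxy)methyl]-5-bromo-7-methoxy-2,3-dihydrobenzofuran; 13 4-methoxy-2-methylidene-4-oxobutanoic acid (monomethyl itaconate)
Product: 14 (E)-3-{(2S,3R)-2-[4-(benzyloxy)-3-methoxyphenyl]-3-[(benzyloxy)methyl]-7-methoxy-2,3-dihydrobenzofuran-5-yl}-2-(2-methoxy-2-oxoethyl)acrylic acid
Conditions: Pd(OAc)2 (5 mol %), P(o-tol)3 (12 mol %), Et3N (3 equiv), DMF, 100 °C
Reagents that add atoms: none
Why: Mizoroki–Heck arylation of an itaconate at its terminal CH2, with syn insertion and syn β-hydride elimination toward the benzylic hydrogen, should give the aryl-conjugated E-benzylidenesuccinate half-ester.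

Step 9
Reactants: 14 (E)-3-{(2S,3R)-2-[4-(benzyloxy)-3-methoxyphenyl]-3-[(benzyloxy)methyl]-7-methoxy-2,3-dihydrobenzofuran-5-yl}-2-(2-methoxy-2-oxoethyl)acrylic acid
Product: 15 (2R)-2-({(2S,3R)-2-[4-(benzyloxy)-3-methoxyphenyl]-3-[(benzyloxy)methyl]-7-methoxy-2,3-dihydrobenzofuran-5-yl}methyl)-4-methoxy-4-oxobutanoic acid
Conditions: [Rh(cod)((S,S)-Et-DuPHOS)]BF4 (1 mol %), H2 (6 bar), MeOH, rt
Reagents that add atoms: none
Why: Rh–bisphospholane asymmetric hydrogenation of a β-aryl itaconate, chelated through the alkene and the CH2CO2Me carbonyl, sets the new centre (R) under catalyst control because the existing centres are remote, and the homogeneous catalyst leaves benzyl ethers intact.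

Step 10
Reactants: 15 (2R)-2-({(2S,3R)-2-[4-(benzyloxy)-3-methoxyphenyl]-3-[(benzyloxy)methyl]-7-methoxy-2,3-dihydrobenzofuran-5-yl}methyl)-4-methoxy-4-oxobutanoic acid
Product: 17 (4R)-4-({(2S,3R)-2-[4-(benzyloxy)-3-methoxyphenyl]-3-[(benzyloxy)methyl]-7-methoxy-2,3-dihydrobenzofuran-5-yl}methyl)dihydrofuran-2(3H)-one, via hydroxy ester 16 (not isolated)
Conditions: BH3·SMe2 (1.5 equiv), THF, 0 °C to rt; MeOH quench; TsOH·H2O (cat.), CH2Cl2, rt
Reagents that add atoms: none
Why: Borane reduces the free carboxylic acid much faster than the methyl ester, and the resulting γ-hydroxy ester lactonises (5-exo-trig acyl substitution) without touching the stereocentre.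

Step 11
Reactants: 18 [4-(benzyloxy)-3-methoxyphenyl]methanol
Product: 19 1-(benzyloxy)-4-(bromomethyl)-2-methoxybenzene
Conditions: PBr3 (0.4 equiv), Et2O, 0 °C; used without storage
Reagents that add atoms: phosphorus tribromide, BrP(Br)Br
Why: Standard conversion of an electron-rich benzylic alcohol into the bromide through its phosphite ester.

Step 12
Reactants: 17 (4R)-4-({(2S,3R)-2-[4-(benzyloxy)-3-methoxyphenyl]-3-[(benzyloxy)methyl]-7-methoxy-2,3-dihydrobenzofuran-5-yl}methyl)dihydrofuran-2(3H)-one; 19 1-(benzyloxy)-4-(bromomethyl)-2-methoxybenzene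
Product: 21 (3R,4R)-3-[4-(benzyloxy)-3-methoxybenzyl]-4-({(2S,3R)-2-[4-(benzyloxy)-3-methoxyphenyl]-3-[(benzyloxy)methyl]-7-methoxy-2,3-dihydrobenzofuran-5-yl}methyl)dihydrofuran-2(3H)-one (tri-O-benzyl-lappaol A), via lithium enolate 20 (not isolated)
Conditions: LiHMDS (1.1 equiv), THF, −78 °C; then 19, DMPU, −78 to −30 °C
Reagents that add atoms: lithium hexamethyldisilazide, [Li+].C[Si](C)(C)[N-][Si](C)(C)C (lithium stays only in 20)
Why: Alkylation of a β-substituted γ-butyrolactone enolate takes place on the face opposite the Cβ substituent, the classical entry to trans-dibenzylbutyrolactone lignans, so Cα is set (R) and is also the thermodynamically favoured epimer.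

Step 13
Reactants: 21 tri-O-benzyl-lappaol A
Product: 22 lappaol A
Conditions: H2 (1 atm), 10 % Pd/C, EtOAc–EtOH, rt; stopped once the last benzyl ether is consumed
Reagents that add atoms: none
Why: Hydrogenolysis removes the two aryl benzyl ethers and the primary benzyl ether, while the secondary, ring-bound benzylic C2–O bond is far more hindered and should persist under these mild conditions; no stereocentre is affected.

**Compound list**
1 | 1-(2-hydroxy-3-methoxyphenyl)ethan-1-one | CC(=O)c1cccc(OC)c1O | starting material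
2 | 1-(5-bromo-2-hydroxy-3-methoxyphenyl)ethan-1-one | CC(=O)c1cc(Br)cc(OC)c1O | intermediate
3 | (E)-1-(5-bromo-2-hydroxy-3-methoxyphenyl)-3-(dimethylamino)prop-2-en-1-one | CN(C)/C=C/C(=O)c1cc(Br)cc(OC)c1O | intermediate
4 | 6-bromo-8-methoxy-4H-chromen-4-one | O=c1ccoc2c(OC)cc(Br)cc12 | intermediate
5 | (4-hydroxy-3-methoxyphenyl)boronic acid | OB(O)c1ccc(O)c(OC)c1 | starting material
6 | [3-methoxy-4-(pivaloyloxy)phenyl]boronic acid | CC(C)(C)C(=O)Oc1ccc(B(O)O)cc1OC | intermediate
7 | (2S)-6-bromo-8-methoxy-2-[3-methoxy-4-(pivaloyloxy)phenyl]chroman-4-one | O=C1C[C@@H](c2ccc(OC(=O)C(C)(C)C)c(OC)c2)Oc2c(OC)cc(Br)cc12 | intermediate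
8 | (2S)-6-bromo-4,8-dimethoxy-2-[3-methoxy-4-(pivaloyloxy)phenyl]-2H-chromene | COC1=C[C@@H](c2ccc(OC(=O)C(C)(C)C)c(OC)c2)Oc2c(OC)cc(Br)cc12 | intermediate
9 | (2R,3R)-3-[acetoxy(phenyl)-λ3-iodanyl]-6-bromo-4,4,8-trimethoxy-2-[3-methoxy-4-(pivaloyloxy)phenyl]chromane (2,3-trans) | COC1(OC)[C@H](I(OC(C)=O)c2ccccc2)[C@@H](c2ccc(OC(=O)C(C)(C)C)c(OC)c2)Oc2c(OC)cc(Br)cc12 | intermediate
10 | methyl (2S,3S)-5-bromo-7-methoxy-2-[3-methoxy-4-(pivaloyloxy)phenyl]-2,3-dihydrobenzofuran-3-carboxylate (2,3-trans) | Brc1cc(OC)c2c(c1)[C@H](C(=O)OC)[C@@H](c1ccc(OC(=O)C(C)(C)C)c(OC)c1)O2 | intermediate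
11 | 4-[(2S,3R)-5-bromo-3-(hydroxymethyl)-7-methoxy-2,3-dihydrobenzofuran-2-yl]-2-methoxyphenol | Brc1cc(OC)c2c(c1)[C@H](CO)[C@@H](c1ccc(O)c(OC)c1)O2 | intermediate
12 | (2S,3R)-2-[4-(benzyloxy)-3-methoxyphenyl]-3-[(benzyloxy)methyl]-5-bromo-7-methoxy-2,3-dihydrobenzofuran | Brc1cc(OC)c2c(c1)[C@H](COCc1ccccc1)[C@@H](c1ccc(OCc3ccccc3)c(OC)c1)O2 | intermediate
13 | 4-methoxy-2-methylidene-4-oxobutanoic acid (monomethyl itaconate) | C=C(CC(=O)OC)C(=O)O | starting material
14 | (E)-benzylidenesuccinic acid 4-methyl ester bearing the (2S,3R)-dihydrobenzofuran-5-yl group of 12 (aryl trans to CO2H) | COC(=O)C/C(C(=O)O)=C\c1cc(OC)c2c(c1)[C@H](COCc1ccccc1)[C@@H](c1ccc(OCc3ccccc3)c(OC)c1)O2 | intermediate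
15 | (2R)-2-(arylmethyl)succinic acid 4-methyl ester, aryl = (2S,3R)-dihydrobenzofuran-5-yl group of 12 | OC(=O)[C@H](Cc1cc(OC)c2c(c1)[C@H](COCc1ccccc1)[C@@H](c1ccc(OCc3ccccc3)c(OC)c1)O2)CC(=O)OC | intermediate
16 | methyl (3R)-3-(arylmethyl)-4-hydroxybutanoate, aryl as in 15 | OC[C@H](Cc1cc(OC)c2c(c1)[C@H](COCc1ccccc1)[C@@H](c1ccc(OCc3ccccc3)c(OC)c1)O2)CC(=O)OC | intermediate
17 | (4R)-4-(arylmethyl)dihydrofuran-2(3H)-one, aryl as in 15 | O=C1C[C@@H](Cc2cc(OC)c3c(c2)[C@H](COCc2ccccc2)[C@@H](c2ccc(OCc4ccccc4)c(OC)c2)O3)CO1 | intermediate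
18 | [4-(benzyloxy)-3-methoxyphenyl]methanol | OCc1ccc(OCc2ccccc2)c(OC)c1 | starting material
19 | 1-(benzyloxy)-4-(bromomethyl)-2-methoxybenzene | BrCc1ccc(OCc2ccccc2)c(OC)c1 | intermediate
20 | lithium enolate of lactone 17 | [Li+].[O-]C1=C[C@@H](Cc2cc(OC)c3c(c2)[C@H](COCc2ccccc2)[C@@H](c2ccc(OCc4ccccc4)c(OC)c2)O3)CO1 | intermediate
21 | tri-O-benzyl-lappaol A, (3R,4R)-trans lactone, (2S,3R)-dihydrobenzofuran | COc1cc(C[C@H]2C(=O)OC[C@@H]2Cc2cc(OC)c3c(c2)[C@H](COCc2ccccc2)[C@@H](c2ccc(OCc4ccccc4)c(OC)c2)O3)ccc1OCc1ccccc1 | intermediate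
22 | lappaol A | COc1cc(C[C@H]2C(=O)OC[C@@H]2Cc2cc(OC)c3c(c2)[C@H](CO)[C@@H](c2ccc(O)c(OC)c2)O3)ccc1O | target

**Totals**
Total step count: 13.
Longest linear sequence: 11 steps (1, 2, 4, 5, 6, 7, 8, 9, 10, 12, 13).

**Steps most likely to fail**

**Step 5.**
- What may go wrong: a competing 1,2-shift of the C2 aryl group, solvolytic displacement of the iodane at C3, or acid-induced ionisation of the C2–O bond before the shift, with erosion of enantiopurity.
- Fallback: it sets out from 7 and returns at 10. It replaces the oxidation by a cycloaddition and nitrogen-extrusion ring contraction.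
- Enol ether 8 is made separately (HC(OMe)3, cat. TsOH) and isolated.
- It is then warmed with tosyl azide in MeCN. The azide should add to C3=C4 on the face opposite the C2 aryl group to give the fused triazoline F1.
- F1 opens to a C3-diazonium and C4-sulfonamide-anion pair and loses nitrogen. The push from C4 allows only a C4 substituent, the benzo carbon C4a, to migrate.
- This gives the trans methyl N-tosylimidate F2. Mild aqueous acid (1 M HCl, THF) hydrolyses it to ester 10.

**Step 4.**
- What may go wrong: slow migratory insertion with protodeboronation of 6, or insufficient facial selectivity on the 8-methoxy-substituted chromone.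
- Fallback: it sets out from 2 and returns at 7. It uses the chalcone route followed by a kinetic resolution.
- Vanillin is acylated (PivCl, Et3N) to 4-formyl-2-methoxyphenyl pivalate F3.
- A BF3·OEt2-mediated Claisen–Schmidt condensation with 2 gives the 2'-hydroxychalcone F4.
- NaOAc in refluxing EtOH closes F4 by oxa-Michael addition to the racemic flavanone F5.
- Rh-catalysed asymmetric transfer hydrogenation ([Cp*RhCl((R,R)-TsDPEN)], HCO2H–Et3N, EtOAc, rt) should reduce only the 2R enantiomer, to the cis-(2R,4R)-flavan-4-ol F6.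
- The unreacted ketone is (S)-7, which is separated by chromatography.

**Step 8.**
- What may go wrong: sluggish oxidative addition of the electron-rich aryl bromide, and β-hydride elimination or double-bond migration toward the CH2CO2Me side, which would spoil the following hydrogenation.
- Fallback: it sets out from 12 and returns at 17. It uses carbonyl chemistry instead of a cross-coupling.
- Bromine–lithium exchange (n-BuLi, THF, −78 °C) and DMF give the 5-carbaldehyde F7.
- Stobbe condensation with dimethyl succinate (t-BuOK, t-BuOH) gives the E half-ester F8, with a conjugated CO2Me and a free CH2CO2H.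
- The same Rh catalyst (MeOH, cat. NaOMe) gives the (R)-2-(arylmethyl)succinic acid 1-methyl ester F9.
- Reduction of the ester within the potassium carboxylate by Ca(BH4)2 (CaCl2, NaBH4, EtOH), followed by acidification, closes lactone 17.

**Further compounds**
F1 | step 5 | cis-fused 1-tosyl-1,2,3-triazoline across C3–C4 of enol ether 8, anti to the C2 aryl group | CO[C@@]12N(S(=O)(=O)c3ccc(C)cc3)N=N[C@@H]1[C@@H](c1ccc(OC(=O)C(C)(C)C)c(OC)c1)Oc1c(OC)cc(Br)cc12
F2 | step 5 | methyl (2S,3S)-5-bromo-7-methoxy-2-[3-methoxy-4-(pivaloyloxy)phenyl]-N-tosyl-2,3-dihydrobenzofuran-3-carboximidate | Brc1cc(OC)c2c(c1)[C@H](C(OC)=NS(=O)(=O)c1ccc(C)cc1)[C@@H](c1ccc(OC(=O)C(C)(C)C)c(OC)c1)O2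
F3 | step 4 | 4-formyl-2-methoxyphenyl pivalate | O=Cc1ccc(OC(=O)C(C)(C)C)c(OC)c1
F4 | step 4 | (E)-1-(5-bromo-2-hydroxy-3-methoxyphenyl)-3-[3-methoxy-4-(pivaloyloxy)phenyl]prop-2-en-1-one | O=C(/C=C/c1ccc(OC(=O)C(C)(C)C)c(OC)c1)c1cc(Br)cc(OC)c1O
F5 | step 4 | racemic 6-bromo-8-methoxy-2-[3-methoxy-4-(pivaloyloxy)phenyl]chroman-4-one | O=C1CC(c2ccc(OC(=O)C(C)(C)C)c(OC)c2)Oc2c(OC)cc(Br)cc12
F6 | step 4 | (2R,4R)-6-bromo-8-methoxy-2-[3-methoxy-4-(pivaloyloxy)phenyl]chroman-4-ol (2,4-cis) | O[C@@H]1C[C@H](c2ccc(OC(=O)C(C)(C)C)c(OC)c2)Oc2c(OC)cc(Br)cc12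
F7 | step 8 | (2S,3R)-2-[4-(benzyloxy)-3-methoxyphenyl]-3-[(benzyloxy)methyl]-7-methoxy-2,3-dihydrobenzofuran-5-carbaldehyde | O=Cc1cc(OC)c2c(c1)[C@H](COCc1ccccc1)[C@@H](c1ccc(OCc3ccccc3)c(OC)c1)O2
F8 | step 8 | (E)-3-(methoxycarbonyl)-4-aryl-but-3-enoic acid, aryl = (2S,3R)-dihydrobenzofuran-5-yl group of 12 | OC(=O)C/C(C(=O)OC)=C\c1cc(OC)c2c(c1)[C@H](COCc1ccccc1)[C@@H](c1ccc(OCc3ccccc3)c(OC)c1)O2
F9 | step 8 | (3R)-3-(methoxycarbonyl)-4-arylbutanoic acid, aryl as in F8 | COC(=O)[C@H](Cc1cc(OC)c2c(c1)[C@H](COCc1ccccc1)[C@@H](c1ccc(OCc3ccccc3)c(OC)c1)O2)CC(=O)O
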